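The vessel is closed, stirred and isothermal, so its target at the end is what forms early minus what is lost afterwards.

| setting | east | south-west | spring | noon |
|---|---|---|---|---|
| starting material | 20 mM | 20 mM | 20 mM | 20 mM |
| protic impurity | 7.3 mM | 10 mM | 12.0 mM | 4.00 mM |
| temperature | −5 °C | 15 °C | 30 °C | 0 °C |
| remark | run made earlier | run made earlier |  |  |
| time |  |  | 15 min | 15 min |

| run | time / min | target / % | starting material / % |
|---|---|---|---|
| east | 1.33 | 67.1 | 30.9 |
| east | 4.00 | 96.1 | 0.7 |
| east | 8.00 | 96.7 | 0 |
| east | 10.0 | 97.0 | 0 |
| east | 15.0 | 96.2 | 0 |
| south-west | 0.667 | 96.8 | 0 |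
| south-west | 1.33 | 96.2 | 0 |
| south-west | 2.00 | 96.0 | 0.2 |
| south-west | 4.00 | 93.9 | 0 |
| south-west | 8.00 | 90.7 | 0 |

(scatter of a reading: 0.3 percentage points)

- the winner by amount of target, in percent of the starting material charged; "neither" if no more than 2 percentage points parts them (spring / noon / neither)
- how much target is there at the end, in percent of the starting material charged: spring
- how much target is there at the end, in percent of the starting material charged: noon

- a reading or a percentage of target counts all its forms, free or not

In the east run 0.7% of the starting material remains after 4.00 min, a time shorter than 15 min, so the forming should be over early in spring and in noon, and the question is how much target lasts to the end. The east run's target holds, reading 96.7% and later 96.2%, but the south-west run's falls from 96.8% to 90.7%. If the rate of loss is k[target], integration gives [target] falling as exp(−kt), and those two south-west readings, taken at 15 °C, give a reading of the loss constant, the fraction of target lost per minute, 0.00888 min⁻¹.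

The reckoning here starts from the east run's 97.0% and assumes a factor of 4 on this constant for the step up to spring's temperature and the equal step down to noon's. That gives 56.9% for spring and 93.8% for noon.

The forecast names noon, with 61% for spring and 95.5% for noon, both higher than this reckoning; of spring it says “Over 15 min that leaves about 60%”.

The flask gives noon as winner, with 72.4% in spring and 97.3% in noon, crystals counted.

    target ⇌ isomer of the product (K = 1.10, k = 2.80 × 10⁻⁵ s⁻¹, Ea = 93.0 kJ mol⁻¹, ΔH = −13.0 kJ mol⁻¹)
    starting material + protic impurity → quenched substrate (k = 0.0870 M⁻¹ s⁻¹, Ea = 41.0 kJ mol⁻¹)
    starting material → target, rate k3*[starting material]/(1 + ([starting material]/sat3)) (16.0 mM, k = 0.0420 s⁻¹, Ea = 65.0 kJ mol⁻¹)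
    crystals ⇌ target, rate k4*(cs4 - [target]) while solid is left; crystals form when [target] > cs4 (solubility = 8.60 mM, k = 0.00360 s⁻¹)
    (constants at 0 °C)

Spring stands above 56.9%: its target is 74.3% after 7.50 min and 71.8% after 150 min, so it levels off where exp(−kt) keeps falling. A flask like noon kept at 15 °C sits at the temperature where 0.00888 min⁻¹ was read, so no factor enters, and the same reckoning gives 84.9%. That flask holds 88.8% of target, higher than reckoned, beside 10.5% of isomer of the product.

The earlier runs and the new flask stem from a simulated flask with constants of no real substance, and the scatter is random.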